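**Plan**

- Locants are those of the target as a 9-oxabicyclo[6.2.1]undecane: C1 (lactone α-carbon), C2 (carries the acetoxymethylidene), C3=C4, C5=C6(CH3), C7, C8 (O-bearing), O9, C10 (C=O), C11 (carries the side chain).
- Retrosynthetic cuts, in order: enol acetate back to the C2 aldehyde (stored as dimethyl acetal); C1–H back to C1–SO2Ph; C3=C4 back to a C4 carbinol; C4–C5, which opens the nine-membered ring to a vinyl iodide and an aldehyde; C1–C2; last, C10–C1 and C11–C8 of the γ-lactone together.
- Feature used: in the five-membered lactone ring, C8 and C10 are joined through O9 and flank the C11–C1 pair. A C8 radical that already carries O9–C10 as a carbonate can therefore add to a C11=C1 double bond whose C1 bears a sulfonyl group, and the C1 carbanion then closes onto C10.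
- Forward: acid 10 (5 steps) and vinyl sulfone 15 (2 steps) are joined in that annulation, so the lactone arises first. The C2–C4 unit is then attached at C1 and the nine-membered ring is closed at C4–C5. Dehydration, desulfonylation, acetal hydrolysis and enol acetylation finish the route.
- Stereochemistry: the side-chain centre comes from (S)-citronellyl bromide. C8 and C11 arise in the key step, where only weak control is expected: isomers are separated, and only the 4,5-trans lactone can be bridged. C1 is fixed by protonation at the bridgehead. E-C5=C6 comes from syn-carboalumination, Z-C3=C4 is enforced by the ring, and the Z enol acetate comes from the extended enolate.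

Key step: step 8

Remark: compounds 7 to 10 are racemic at the future C8, which is acceptable because this carbon becomes a planar radical in step 8; compounds 19 to 23 carry temporary, unassigned centres (future C2 and C4) that are removed later.

**Route**

Step 1
Reactants: 1 prop-2-yn-1-ol
Product: 3 (E)-3-iodo-2-methylprop-2-en-1-ol, via alkenylalane 2 (not isolated)
Conditions: AlMe3 (3 equiv), Cp2ZrCl2 (0.25 equiv), CH2Cl2, 0 °C to rt; then I2, THF, −30 to 0 °C
Reagents that add atoms: trimethylaluminium C[Al](C)C; iodine II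
Why: Zirconium-catalysed syn-carboalumination of the terminal alkyne (Negishi carboalumination) puts methyl on the internal and aluminium on the terminal carbon, and iodinolysis of the C–Al bond with retention should give the E vinyl iodide that later becomes the E-C5=C6 bond.

Step 2
Reactants: 3 (E)-3-iodo-2-methylprop-2-en-1-ol
Product: 4 (E)-3-bromo-1-iodo-2-methylprop-1-ene
Conditions: CBr4, PPh3, CH2Cl2, 0 °C
Reagents that add atoms: carbon tetrabromide BrC(Br)(Br)Br
Why: Appel bromination of the primary allylic alcohol proceeds by SN2 displacement of the alkoxyphosphonium group and leaves the vinyl iodide geometry untouched.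

Step 3
Reactants: 5 2,2-dimethyl-1,3-dioxolan-4-one; 4 (E)-3-bromo-1-iodo-2-methylprop-1-ene
Product: 7 rac-5-[(E)-3-iodo-2-methylprop-2-en-1-yl]-2,2-dimethyl-1,3-dioxolan-4-one, via lithium enolate 6 (not isolated)
Conditions: LiN(iPr)2, THF, −78 °C; then 4, −78 to −20 °C
Reagents that add atoms: none
Why: C-alkylation of the glycolate-type lithium enolate with the reactive allylic bromide (enolate alkylation) forms the C7–C8 bond, and the new centre may be racemic because it becomes a planar radical in step 8.

Step 4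
Reactants: 7 rac-5-[(E)-3-iodo-2-methylprop-2-en-1-yl]-2,2-dimethyl-1,3-dioxolan-4-one
Product: 8 rac-(E)-2-hydroxy-5-iodo-4-methylpent-4-enoic acid
Conditions: 1 M HCl, THF, rt
Reagents that add atoms: none
Why: Acid-catalysed hydrolysis of the acetonide-type dioxolanone (acetal hydrolysis) releases acetone and the free α-hydroxy acid.

Step 5
Reactants: 8 rac-(E)-2-hydroxy-5-iodo-4-methylpent-4-enoic acid
Product: 10 rac-(E)-5-iodo-2-[(methoxycarbonyl)oxy]-4-methylpent-4-enoic acid, via mixed anhydride 9 (not isolated)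
Conditions: ClCO2Me (2.2 equiv), pyridine (3 equiv), CH2Cl2, 0 °C; then H2O, rt
Reagents that add atoms: methyl chloroformate COC(=O)Cl
Why: Acylation with the chloroformate turns the hydroxyl into the methyl carbonate (the future O9–C10 unit) and the carboxyl into a mixed carbonic anhydride, and only the much more electrophilic anhydride is hydrolysed on addition of water (chemoselective hydrolysis), which returns the free acid.

Step 6
Reactants: 11 (3S)-1-bromo-3,7-dimethyloct-6-ene ((S)-citronellyl bromide)
Product: 12 {[(3S)-3,7-dimethyloct-6-en-1-yl]sulfonyl}benzene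
Conditions: PhSO2Na, Bu4NI (cat.), DMF, 60 °C
Reagents that add atoms: sodium benzenesulfinate [Na+].[O-]S(=O)c1ccccc1
Why: SN2 S-alkylation of the sulfinate by the primary bromide gives the sulfone without touching the stereocentre, which is taken from the chiral pool and becomes the side-chain centre of the target.

Step 7
Reactants: 12 {[(3S)-3,7-dimethyloct-6-en-1-yl]sulfonyl}benzene
Product: 15 {[(1E,3S)-3,7-dimethylocta-1,6-dien-1-yl]sulfonyl}benzene, via lithiated sulfone 13 (not isolated), via selanyl sulfone 14 (not isolated)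
Conditions: n-BuLi, THF, −78 °C; PhSeCl, −78 °C; then NaIO4, NaHCO3, MeOH–H2O, rt
Reagents that add atoms: none
Why: Selenenylation of the α-sulfonyl carbanion followed by oxidation and syn-elimination of the selenoxide (selenoxide elimination) can only form the double bond towards the sole β-hydrogens on the neighbouring CH2, which should give the E vinyl sulfone with the allylic stereocentre intact.

Step 8
Reactants: 10 rac-(E)-5-iodo-2-[(methoxycarbonyl)oxy]-4-methylpent-4-enoic acid; 15 {[(1E,3S)-3,7-dimethylocta-1,6-dien-1-yl]sulfonyl}benzene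
Product: 17 (3R,4S,5S)-5-[(E)-3-iodo-2-methylprop-2-en-1-yl]-4-[(2S)-6-methylhept-5-en-2-yl]-3-(phenylsulfonyl)oxolan-2-one, via carbanion 16 (not isolated)
Conditions: KOtBu (1.0 equiv), [Ir(dF(CF3)ppy)2(dtbbpy)]PF6 (2 mol %), 15 (1.5 equiv), dry DMF, blue LEDs (450 nm), rt; then 0.5 M HCl
Reagents that add atoms: none
Why: Proposed new method: the photoexcited iridium complex should oxidise the carboxylate of 10, CO2 is lost, and the nucleophilic α-(methoxycarbonyloxy)alkyl radical adds to the β-carbon of vinyl sulfone 15 (bond C8–C11); the α-sulfonyl radical is then reduced by the divalent iridium species to carbanion 16, which attacks the carbonate carbonyl on the neighbouring oxygen and expels methoxide (bond C10–C1). The closest known reaction types are the photoredox decarboxylative Giese addition of α-oxy acids to vinyl sulfones and the acylation of sulfonyl carbanions by carbonates, merged here into one radical–polar crossover [3+2] annulation. The only ring closed is the γ-lactone, by 5-exo-trig nucleophilic acyl substitution at C10. C11 is set by attack on the vinyl sulfone face anti to the larger homoprenyl arm of the adjacent side-chain centre (allylic hydrogen eclipsing the double bond) and C8 by approach of the radical with its iodoallyl arm turned away from that substituent, which should favour the 4,5-trans lactone, although this acyclic control is expected to be weak; C1 stays epimerisable and is settled in step 12. The step needs β-regioselectivity (secured by the sulfonyl group), acyl transfer faster than protonation of 16 (aprotic medium, no acid stronger than methanol, five-membered transition state) and survival of the vinyl iodide and the prenyl double bond (poor acceptors for a nucleophilic radical). Stereoisomers that form are removed by chromatography here, and a 4,5-cis lactone could not be bridged in step 10 in any case.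

Step 9
Reactants: 17 (3R,4S,5S)-5-[(E)-3-iodo-2-methylprop-2-en-1-yl]-4-[(2S)-6-methylhept-5-en-2-yl]-3-(phenylsulfonyl)oxolan-2-one; 18 (E)-4,4-dimethoxybut-2-enal
Product: 19 3-[(3R,4S,5S)-5-[(E)-3-iodo-2-methylprop-2-en-1-yl]-4-[(2S)-6-methylhept-5-en-2-yl]-2-oxo-3-(phenylsulfonyl)oxolan-3-yl]-4,4-dimethoxybutanal (epimers at C3 of the butanal chain)
Conditions: DBU (0.2 equiv), CH2Cl2, 0 °C to rt
Reagents that add atoms: none
Why: The C–H flanked by sulfonyl and lactone carbonyl is removed by catalytic amidine base and the soft carbanion adds 1,4 to the enal at its acetal-bearing β-carbon (Michael addition), forming C1–C2 on the lactone face anti to the side chain at C11 and therefore cis to the iodoallyl arm at C8, while the new chain centre (future C2) forms unselectively and is erased in step 14.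

Step 10
Reactants: 19 3-[(3R,4S,5S)-5-[(E)-3-iodo-2-methylprop-2-en-1-yl]-4-[(2S)-6-methylhept-5-en-2-yl]-2-oxo-3-(phenylsulfonyl)oxolan-3-yl]-4,4-dimethoxybutanal
Product: 20 (1R,5E,8S,11S)-2-(dimethoxymethyl)-4-hydroxy-6-methyl-11-[(2S)-6-methylhept-5-en-2-yl]-1-(phenylsulfonyl)-9-oxabicyclo[6.2.1]undec-5-en-10-one (epimers at C2 and C4)
Conditions: CrCl2 (8 equiv), NiCl2 (0.1 equiv), DMSO–THF, rt, 0.002 M; aqueous work-up
Reagents that add atoms: none
Why: In this Nozaki–Hiyama–Kishi reaction the nickel-catalysed activation of the vinyl C–I bond and transmetalation to chromium give a vinylchromium species that adds chemoselectively to the aldehyde with retention of the E geometry, the quaternary C1 and the cis arrangement of the two arms on the lactone favouring closure of the nine-membered ring, while the carbinol centre forms unselectively and is removed in step 11.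

Step 11
Reactants: 20 (1R,5E,8S,11S)-2-(dimethoxymethyl)-4-hydroxy-6-methyl-11-[(2S)-6-methylhept-5-en-2-yl]-1-(phenylsulfonyl)-9-oxabicyclo[6.2.1]undec-5-en-10-one
Product: 21 (1R,3Z,5E,8S,11S)-2-(dimethoxymethyl)-6-methyl-11-[(2S)-6-methylhept-5-en-2-yl]-1-(phenylsulfonyl)-9-oxabicyclo[6.2.1]undeca-3,5-dien-10-one (epimers at C2)
Conditions: Burgess reagent, toluene, 70 °C
Reagents that add atoms: none
Why: In the Burgess dehydration the sulfamate ester of the allylic alcohol undergoes syn-elimination with a hydrogen on C3 (the only β-hydrogens), and inside the nine-membered ring next to the E-C5=C6 bond the new C3=C4 bond should form with Z geometry, which completes the conjugated diene.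

Step 12
Reactants: 21 (1R,3Z,5E,8S,11S)-2-(dimethoxymethyl)-6-methyl-11-[(2S)-6-methylhept-5-en-2-yl]-1-(phenylsulfonyl)-9-oxabicyclo[6.2.1]undeca-3,5-dien-10-one
Product: 22 (1S,3Z,5E,8S,11R)-2-(dimethoxymethyl)-6-methyl-11-[(2S)-6-methylhept-5-en-2-yl]-9-oxabicyclo[6.2.1]undeca-3,5-dien-10-one (epimers at C2)
Conditions: SmI2 (3 equiv), THF–HMPA–MeOH, −78 °C
Reagents that add atoms: none
Why: Reductive desulfonylation of the α-sulfonyl lactone by two single-electron transfers from samarium diiodide cleaves the C1–S bond, and protonation at the bridgehead can only give the lactone bridge cis across the ring, so the C1 stereocentre is dictated by the bicyclic skeleton.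

Step 13
Reactants: 22 (1S,3Z,5E,8S,11R)-2-(dimethoxymethyl)-6-methyl-11-[(2S)-6-methylhept-5-en-2-yl]-9-oxabicyclo[6.2.1]undeca-3,5-dien-10-one
Product: 23 (1S,3Z,5E,8S,11R)-6-methyl-11-[(2S)-6-methylhept-5-en-2-yl]-10-oxo-9-oxabicyclo[6.2.1]undeca-3,5-diene-2-carbaldehyde (epimers at C2)
Conditions: pyridinium p-toluenesulfonate (cat.), acetone–H2O, 40 °C
Reagents that add atoms: water O
Why: Mild acid-catalysed hydrolysis of the dimethyl acetal (acetal hydrolysis) unveils the aldehyde without opening the lactone, and the configuration at C2 is irrelevant because this carbon becomes sp2 in step 14.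

Step 14
Reactants: 23 (1S,3Z,5E,8S,11R)-6-methyl-11-[(2S)-6-methylhept-5-en-2-yl]-10-oxo-9-oxabicyclo[6.2.1]undeca-3,5-diene-2-carbaldehyde
Product: 24 [(Z)-[(1S,3Z,5E,8S,11R)-6-methyl-11-[(2S)-6-methylhept-5-en-2-yl]-10-oxo-9-oxabicyclo[6.2.1]undeca-3,5-dien-2-ylidene]methyl] acetate
Conditions: Ac2O, Et3N, DMAP (cat.), CH2Cl2, 0 °C to rt
Reagents that add atoms: acetic anhydride CC(=O)OC(C)=O
Why: Amine-mediated O-acetylation of the extended enolate (enol ester formation) removes the acidic C2–H, which is α to the aldehyde and allylic to the ring diene, and acetylation should occur in the zigzag arrangement with oxygen anti to C3 and syn to C1 (as in the formation of 1-acetoxybuta-1,3-diene), which is the Z enol acetate of the target.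

**Compound list**

1 | prop-2-yn-1-ol | C#CCO | starting material
2 | dimethyl[(E)-3-(dimethylalumanyloxy)-2-methylprop-1-en-1-yl]alumane | C[Al](C)OC/C(C)=C/[Al](C)C | intermediate (not isolated)
3 | (E)-3-iodo-2-methylprop-2-en-1-ol | OC/C(C)=C/I | intermediate
4 | (E)-3-bromo-1-iodo-2-methylprop-1-ene | BrC/C(C)=C/I | intermediate
5 | 2,2-dimethyl-1,3-dioxolan-4-one | CC1(C)OCC(=O)O1 | starting material
6 | lithium 2,2-dimethyl-1,3-dioxol-4-olate | [Li+].CC1(C)OC=C([O-])O1 | intermediate (not isolated)
7 | rac-5-[(E)-3-iodo-2-methylprop-2-en-1-yl]-2,2-dimethyl-1,3-dioxolan-4-one | CC1(C)OC(C/C(C)=C/I)C(=O)O1 | intermediate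
8 | rac-(E)-2-hydroxy-5-iodo-4-methylpent-4-enoic acid | OC(C/C(C)=C/I)C(=O)O | intermediate
9 | rac-(E)-5-iodo-2-[(methoxycarbonyl)oxy]-4-methylpent-4-enoic methyl carbonic anhydride | COC(=O)OC(C/C(C)=C/I)C(=O)OC(=O)OC | intermediate (not isolated)
10 | rac-(E)-5-iodo-2-[(methoxycarbonyl)oxy]-4-methylpent-4-enoic acid | COC(=O)OC(C/C(C)=C/I)C(=O)O | intermediate
11 | (3S)-1-bromo-3,7-dimethyloct-6-ene ((S)-citronellyl bromide) | BrCC[C@@H](C)CCC=C(C)C | starting material
12 | {[(3S)-3,7-dimethyloct-6-en-1-yl]sulfonyl}benzene | O=S(=O)(CC[C@@H](C)CCC=C(C)C)c1ccccc1 | intermediate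
13 | lithium (3S)-3,7-dimethyl-1-(phenylsulfonyl)oct-6-en-1-ide | [Li+].O=S(=O)([CH-]C[C@@H](C)CCC=C(C)C)c1ccccc1 | intermediate (not isolated)
14 | {[(3S)-3,7-dimethyl-1-(phenylselanyl)oct-6-en-1-yl]sulfonyl}benzene (epimers at C1) | O=S(=O)(C(C[C@@H](C)CCC=C(C)C)[Se]c1ccccc1)c1ccccc1 | intermediate (not isolated)
15 | {[(1E,3S)-3,7-dimethylocta-1,6-dien-1-yl]sulfonyl}benzene | O=S(=O)(/C=C/[C@@H](C)CCC=C(C)C)c1ccccc1 | intermediate
16 | potassium (2S,3S,5E)-6-iodo-3-[(methoxycarbonyl)oxy]-5-methyl-2-[(2S)-6-methylhept-5-en-2-yl]-1-(phenylsulfonyl)hex-5-en-1-ide | [K+].COC(=O)O[C@@H](C/C(C)=C/I)[C@H]([C@@H](C)CCC=C(C)C)[CH-]S(=O)(=O)c1ccccc1 | intermediate (not isolated)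
17 | (3R,4S,5S)-5-[(E)-3-iodo-2-methylprop-2-en-1-yl]-4-[(2S)-6-methylhept-5-en-2-yl]-3-(phenylsulfonyl)oxolan-2-one | O=C1O[C@@H](C/C(C)=C/I)[C@H]([C@@H](C)CCC=C(C)C)[C@H]1S(=O)(=O)c1ccccc1 | intermediate
18 | (E)-4,4-dimethoxybut-2-enal | O=C/C=C/C(OC)OC | starting material
19 | 3-[(3R,4S,5S)-5-[(E)-3-iodo-2-methylprop-2-en-1-yl]-4-[(2S)-6-methylhept-5-en-2-yl]-2-oxo-3-(phenylsulfonyl)oxolan-3-yl]-4,4-dimethoxybutanal (epimers at C3 of the chain) | O=C1O[C@@H](C/C(C)=C/I)[C@H]([C@@H](C)CCC=C(C)C)[C@@]1(S(=O)(=O)c1ccccc1)C(CC=O)C(OC)OC | intermediate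
20 | (1R,5E,8S,11S)-2-(dimethoxymethyl)-4-hydroxy-6-methyl-11-[(2S)-6-methylhept-5-en-2-yl]-1-(phenylsulfonyl)-9-oxabicyclo[6.2.1]undec-5-en-10-one (epimers at C2 and C4) | O=C1O[C@H]2C/C(C)=C/C(O)CC(C(OC)OC)[C@]1(S(=O)(=O)c1ccccc1)[C@H]2[C@@H](C)CCC=C(C)C | intermediate
21 | (1R,3Z,5E,8S,11S)-2-(dimethoxymethyl)-6-methyl-11-[(2S)-6-methylhept-5-en-2-yl]-1-(phenylsulfonyl)-9-oxabicyclo[6.2.1]undeca-3,5-dien-10-one (epimers at C2) | O=C1O[C@H]2C/C(C)=C/C=C\C(C(OC)OC)[C@]1(S(=O)(=O)c1ccccc1)[C@H]2[C@@H](C)CCC=C(C)C | intermediate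
22 | (1S,3Z,5E,8S,11R)-2-(dimethoxymethyl)-6-methyl-11-[(2S)-6-methylhept-5-en-2-yl]-9-oxabicyclo[6.2.1]undeca-3,5-dien-10-one (epimers at C2) | O=C1O[C@H]2C/C(C)=C/C=C\C(C(OC)OC)[C@@H]1[C@H]2[C@@H](C)CCC=C(C)C | intermediate
23 | (1S,3Z,5E,8S,11R)-6-methyl-11-[(2S)-6-methylhept-5-en-2-yl]-10-oxo-9-oxabicyclo[6.2.1]undeca-3,5-diene-2-carbaldehyde (epimers at C2) | O=C1O[C@H]2C/C(C)=C/C=C\C(C=O)[C@@H]1[C@H]2[C@@H](C)CCC=C(C)C | intermediate
24 | [(Z)-[(1S,3Z,5E,8S,11R)-6-methyl-11-[(2S)-6-methylhept-5-en-2-yl]-10-oxo-9-oxabicyclo[6.2.1]undeca-3,5-dien-2-ylidene]methyl] acetate | CC(=O)O/C=C1/C=C\C=C(/C)C[C@@H]2OC(=O)[C@H]1[C@H]2[C@@H](C)CCC=C(C)C | target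

**Step count and risks**

Total number of steps: 14. Longest linear sequence: 12 steps (steps 1 to 5, then 8 to 14).

Steps most likely to fail:

1. Step 8 (proposed new method). The α-sulfonyl radical or carbanion may be lost by hydrogen or proton transfer, or by attack on the prenyl double bond, before the acyl transfer takes place, and the radical addition may distinguish the faces of both partners only weakly. The fallback sets out from 10 and 15 and separates the two events with known chemistry. A standard decarboxylative Giese addition in the presence of water ([Ir(dF(CF3)ppy)2(dtbbpy)]PF6, K2HPO4, DMF–H2O, blue LEDs) should give the open-chain carbonate methyl (4S,5S,1E)-1-iodo-2-methyl-5-[(2S)-6-methylhept-5-en-2-yl]-6-(phenylsulfonyl)hex-1-en-4-yl carbonate F1, from which the unwanted diastereomers are removed by chromatography. Treatment of F1 with LiN(SiMe3)2 in THF at −78 to 0 °C then closes the lactone by acylation of the sulfonyl carbanion and comes back to the route at 17.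

2. Step 10. Intermolecular coupling and simple reduction of the vinyl iodide may outrun closure of the strained nine-membered ring. The fallback sets out from 17 and closes the ring by olefin metathesis instead. Iridium-catalysed branched allylic alkylation of 17 with methyl (E)-4,4-dimethoxybut-2-en-1-yl carbonate ([Ir(cod)Cl]2, phosphoramidite ligand, DBU, THF) should give (3R,4S,5S)-3-(1,1-dimethoxybut-3-en-2-yl)-5-[(E)-3-iodo-2-methylprop-2-en-1-yl]-4-[(2S)-6-methylhept-5-en-2-yl]-3-(phenylsulfonyl)oxolan-2-one F2. Stille coupling of its vinyl iodide with tributyl(vinyl)stannane (Pd(PPh3)4, DMF) gives the diene (3R,4S,5S)-3-(1,1-dimethoxybut-3-en-2-yl)-5-[(2E)-2-methylpenta-2,4-dien-1-yl]-4-[(2S)-6-methylhept-5-en-2-yl]-3-(phenylsulfonyl)oxolan-2-one F3. Ring-closing metathesis of F3 (second-generation Grubbs catalyst, toluene, high dilution) forms C3=C4 directly and comes back to the route at 21, so that steps 9 to 11 are bypassed.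

3. Step 11. The allylic sulfamate may ionise to a delocalised cation, followed by unselective proton loss or allylic transposition, instead of the clean syn-elimination. The fallback sets out from 20 and replaces the elimination by an oxidation–reduction sequence. Oxidation with Dess–Martin periodinane should give the enone (1R,5E,8S,11S)-2-(dimethoxymethyl)-6-methyl-11-[(2S)-6-methylhept-5-en-2-yl]-1-(phenylsulfonyl)-9-oxabicyclo[6.2.1]undec-5-ene-4,10-dione F4. Kinetic deprotonation at C3 with KN(SiMe3)2 and trapping with PhNTf2 gives the ring-cis dienyl triflate 2-(dimethoxymethyl)-6-methyl-11-[(2S)-6-methylhept-5-en-2-yl]-10-oxo-1-(phenylsulfonyl)-9-oxabicyclo[6.2.1]undeca-3,5-dien-4-yl trifluoromethanesulfonate F5. Palladium-catalysed reduction of F5 with formate (Pd(OAc)2, PPh3, HCO2H, Bu3N, DMF) comes back to the route at 21.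

Further compounds
F1 | step 8 | methyl (4S,5S,1E)-1-iodo-2-methyl-5-[(2S)-6-methylhept-5-en-2-yl]-6-(phenylsulfonyl)hex-1-en-4-yl carbonate | COC(=O)O[C@@H](C/C(C)=C/I)[C@H]([C@@H](C)CCC=C(C)C)CS(=O)(=O)c1ccccc1
F2 | step 10 | (3R,4S,5S)-3-(1,1-dimethoxybut-3-en-2-yl)-5-[(E)-3-iodo-2-methylprop-2-en-1-yl]-4-[(2S)-6-methylhept-5-en-2-yl]-3-(phenylsulfonyl)oxolan-2-one | O=C1O[C@@H](C/C(C)=C/I)[C@H]([C@@H](C)CCC=C(C)C)[C@@]1(S(=O)(=O)c1ccccc1)C(C=C)C(OC)OC
F3 | step 10 | (3R,4S,5S)-3-(1,1-dimethoxybut-3-en-2-yl)-5-[(2E)-2-methylpenta-2,4-dien-1-yl]-4-[(2S)-6-methylhept-5-en-2-yl]-3-(phenylsulfonyl)oxolan-2-one | O=C1O[C@@H](C/C(C)=C/C=C)[C@H]([C@@H](C)CCC=C(C)C)[C@@]1(S(=O)(=O)c1ccccc1)C(C=C)C(OC)OC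
F4 | step 11 | (1R,5E,8S,11S)-2-(dimethoxymethyl)-6-methyl-11-[(2S)-6-methylhept-5-en-2-yl]-1-(phenylsulfonyl)-9-oxabicyclo[6.2.1]undec-5-ene-4,10-dione | O=C1O[C@H]2C/C(C)=C/C(=O)CC(C(OC)OC)[C@]1(S(=O)(=O)c1ccccc1)[C@H]2[C@@H](C)CCC=C(C)C
F5 | step 11 | 2-(dimethoxymethyl)-6-methyl-11-[(2S)-6-methylhept-5-en-2-yl]-10-oxo-1-(phenylsulfonyl)-9-oxabicyclo[6.2.1]undeca-3,5-dien-4-yl trifluoromethanesulfonate (ring double bonds as in 21) | O=C1O[C@H]2C/C(C)=C/C(OS(=O)(=O)C(F)(F)F)=C\C(C(OC)OC)[C@]1(S(=O)(=O)c1ccccc1)[C@H]2[C@@H](C)CCC=C(C)C
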